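**Retrosynthetic overview**

1. Target 15 ⇐ bis-silyl ester 14 (desilylation) ⇐ cis-diol 11 (acetate, then angelate) ⇐ cis-fused α-methylene-γ-lactone 8 (reductive opening). The lactone is a temporary ring C that ties the C3 oxygen to the carbon of the C2 side chain.
2. Key disconnection: the C3a–C3 bond of dihydrofuran ring B, formed by intramolecular Friedel–Crafts attack of C3a on a cyclic acyloxycarbenium ion at C3. The ion is generated from acyclic aryl ether 6 (tert-butyl acrylate plus dimethyl acetal) in one acid-triggered cascade.
3. 6 ⇐ C2–O(aryl) bond by palladium-catalysed dynamic kinetic asymmetric allylic etherification of racemic Morita–Baylis–Hillman carbonate 4 with 2,4-dihydroxyacetophenone 5; 4 ⇐ 1 + 2.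
4. Enabling feature: C3a is ortho to the ring oxygen on C7a, para to the C6 hydroxyl and meta to the C5 acetyl, so it is the most nucleophilic and least hindered arene carbon. C3 is at the aldehyde oxidation level and its oxygen is cis to the C2 side chain, so a cis-fused 5/5 lactone can carry both.
5. Ring order: benzene ring A is bought; temporary lactone ring C, then dihydrofuran ring B, both in step 4; ring C is opened in step 6.

Key step: step 4

Remark on the chemistry: the enantiomer of the DACH-phenyl bisphosphine ligand is chosen to deliver the (R)-ether 6. Whichever one that is, the rest of the route is the same.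

**Route**

Step 1
Reactants: 1 2,2-dimethoxyacetaldehyde (60 wt % in water); 2 tert-butyl acrylate
Product: 3 tert-butyl 3-hydroxy-4,4-dimethoxy-2-methylidenebutanoate (racemic)
Conditions: DABCO (1 equiv), 1,4-dioxane/H2O (1:1), rt
Reagents that add atoms: none
Why: Morita–Baylis–Hillman reaction in which the DABCO–acrylate zwitterion adds to the activated α,α-dialkoxy aldehyde and the amine is then eliminated; the new carbinol centre is racemic, which is harmless because step 3 is stereoconvergent.

Step 2
Reactants: 3 tert-butyl 3-hydroxy-4,4-dimethoxy-2-methylidenebutanoate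
Product: 4 tert-butyl 3-[(methoxycarbonyl)oxy]-4,4-dimethoxy-2-methylidenebutanoate (racemic)
Conditions: ClCO2Me, pyridine, CH2Cl2, 0 °C to rt
Reagents that add atoms: methyl chloroformate, COC(=O)Cl
Why: Standard O-acylation of a secondary allylic alcohol with a chloroformate, which installs the ionisable carbonate leaving group needed for the allylic substitution.

Step 3
Reactants: 4 tert-butyl 3-[(methoxycarbonyl)oxy]-4,4-dimethoxy-2-methylidenebutanoate; 5 2,4-dihydroxyacetophenone
Product: 6 tert-butyl (3R)-3-(4-acetyl-3-hydroxyphenoxy)-4,4-dimethoxy-2-methylidenebutanoate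
Conditions: Pd2(dba)3·CHCl3 (2 mol %), trans-N,N'-(cyclohexane-1,2-diyl)bis(2-diphenylphosphinobenzamide) (6 mol %, enantiomer giving (R)-6), CH2Cl2, rt
Reagents that add atoms: none
Why: Palladium-catalysed asymmetric allylic etherification (Tsuji–Trost type) run as a dynamic kinetic asymmetric transformation, in which both enantiomers of 4 ionise to 2-(alkoxycarbonyl)allyl palladium complexes that equilibrate by π–σ–π interconversion, the non-chelated and more acidic 4-hydroxyl of 5 (deprotonated by the methoxide released from the carbonate) attacks the substituted allyl terminus, and the chiral ligand sets the C–O stereocentre as R.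

Step 4
Reactants: 6 tert-butyl (3R)-3-(4-acetyl-3-hydroxyphenoxy)-4,4-dimethoxy-2-methylidenebutanoate
Product: 8 (3aR,8bR)-7-acetyl-6-hydroxy-3-methylidene-3a,8b-dihydrofuro[3,2-b][1]benzofuran-2(3H)-one (cis-fused methylene lactone), via hydroxylactone 7 (not isolated)
Conditions: TFA/CH2Cl2/H2O (10:10:1), 0 °C to rt; evaporate; then TfOH (5 mol %), HFIP, 0 °C, 0.01 M
Reagents that add atoms: none
Why: Proposed new method: aqueous TFA removes the tert-butyl ester and the dimethyl acetal, the formyl acid closes to hydroxylactone 7, and acid-promoted loss of water from 7 gives a cyclic acyloxycarbenium ion that is attacked by the arene carbon ortho to the ether oxygen and para to the phenol, so that the aryl–C(sp3) bond, the dihydrofuran ring and the benzylic C–O(acyl) centre arise together (the water taken up in forming 7 is given back in the closure). The closest known reaction types are the acid-mediated Friedel–Crafts condensation of pseudo-acids such as 2-formylbenzoic acid or 5-hydroxyfuranones with phenol ethers to γ-aryl lactones and the classical acid cyclisation of aryloxyacetaldehyde acetals onto the ortho carbon; new here is the intramolecular combination that stops at the 3-acyloxy-2,3-dihydrobenzofuran stage. Ring closures: the lactone (ring C) by 5-exo-trig addition of the carboxyl oxygen to the formyl group, the dihydrofuran (ring B) by an electrophilic aromatic substitution that is 5-exo-trig at the C=O+ carbon. The new benzylic stereocentre is controlled by the existing aryloxy-bearing centre through the ring fusion, because only the cis-fused 5/5 lactone is attainable; a trans hydroxy acid formed through the open-chain aldehyde would re-ionise at the p-hydroxybenzylic position and be captured by the carboxyl group on the cis face, so both pathways should converge on the (3aR,8bR) isomer. The step needs site selectivity between the two ortho carbons, secured by the reacting carbon being para to the hydroxyl and unhindered whereas the other lies between two oxygens, and it must stop before loss of the lactone carboxylate with aromatisation to a benzofuran, which the intramolecular carboxyl trap, high dilution, low temperature and only catalytic strong acid in the second stage are meant to secure.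

Step 5
Reactants: 8 (3aR,8bR)-7-acetyl-6-hydroxy-3-methylidene-3a,8b-dihydrofuro[3,2-b][1]benzofuran-2(3H)-one
Product: 9 (3aR,8bR)-6-[(tert-butyldimethylsilyl)oxy]-7-{1-[(tert-butyldimethylsilyl)oxy]ethenyl}-3-methylidene-3a,8b-dihydrofuro[3,2-b][1]benzofuran-2(3H)-one
Conditions: TBSOTf (2.5 equiv), Et3N (4 equiv), CH2Cl2, 0 °C
Reagents that add atoms: tert-butyldimethylsilyl trifluoromethanesulfonate, CC(C)(C)[Si](C)(C)OS(=O)(=O)C(F)(F)F
Why: Silylation with a silyl triflate and an amine base converts the phenol into its silyl ether and the methyl ketone into its silyl enol ether, which masks the ketone against hydride in step 6 and the phenol against acylation in steps 7 and 8.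

Step 6
Reactants: 9 bis-silylated lactone
Product: 11 (2R,3R)-6-[(tert-butyldimethylsilyl)oxy]-5-{1-[(tert-butyldimethylsilyl)oxy]ethenyl}-2-(3-hydroxyprop-1-en-2-yl)-2,3-dihydro-1-benzofuran-3-ol, via lactol 10 (not isolated)
Conditions: iBu2AlH (DIBAL-H, 4 equiv), CH2Cl2, −78 to −20 °C; aq. potassium sodium tartrate work-up
Reagents that add atoms: none
Why: 1,2-Reduction of an α-methylene-γ-butyrolactone by DIBAL-H through the lactol to the 2-methylene-1,4-diol, in which no stereocentre is touched and the silyl enol ether and aryl silyl ether are inert to the hydride at low temperature.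

Step 7
Reactants: 11 cis-diol
Product: 12 2-[(2R,3R)-6-[(tert-butyldimethylsilyl)oxy]-5-{1-[(tert-butyldimethylsilyl)oxy]ethenyl}-3-hydroxy-2,3-dihydro-1-benzofuran-2-yl]prop-2-en-1-yl acetate
Conditions: AcCl (1.05 equiv), 2,4,6-collidine, CH2Cl2, −78 °C
Reagents that add atoms: acetyl chloride, CC(=O)Cl
Why: Rate-based selective acylation, in which acetyl chloride with the hindered base collidine at low temperature acetylates the primary allylic hydroxyl much faster than the hindered secondary benzylic one.

Step 8
Reactants: 12 monoacetate; 13 angelic acid [(2Z)-2-methylbut-2-enoic acid]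
Product: 14 (2R,3R)-2-[3-(acetyloxy)prop-1-en-2-yl]-6-[(tert-butyldimethylsilyl)oxy]-5-{1-[(tert-butyldimethylsilyl)oxy]ethenyl}-2,3-dihydro-1-benzofuran-3-yl (2Z)-2-methylbut-2-enoate
Conditions: 13, 2,4,6-Cl3C6H2COCl, Et3N, toluene, rt; then 12, 80 °C (no DMAP)
Reagents that add atoms: none
Why: Yamaguchi-type esterification through the preformed mixed anhydride of angelic acid and 2,4,6-trichlorobenzoic acid, run without a nucleophilic catalyst, which is the established way to acylate hindered secondary alcohols with retention of the Z geometry of the angelate and of the carbinol configuration.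

Step 9
Reactants: 14 bis-silyl angelate
Product: 15 (2R,3R)-5-acetyl-2-[3-(acetyloxy)prop-1-en-2-yl]-6-hydroxy-2,3-dihydro-1-benzofuran-3-yl (2Z)-2-methylbut-2-enoate (target)
Conditions: HF·pyridine, pyridine/THF, 0 °C to rt
Reagents that add atoms: none
Why: Fluoride-mediated desilylation under buffered acidic conditions cleaves the aryl silyl ether and protodesilylates the silyl enol ether to the methyl ketone, while the acetate, the angelate and the benzylic C–O bond should survive because no free phenoxide is generated that could expel the angelate.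

**Compound list**

1 | 2,2-dimethoxyacetaldehyde | COC(OC)C=O | starting material
2 | tert-butyl acrylate | C=CC(=O)OC(C)(C)C | starting material
3 | tert-butyl 3-hydroxy-4,4-dimethoxy-2-methylidenebutanoate (racemic) | C=C(C(=O)OC(C)(C)C)C(O)C(OC)OC | intermediate
4 | tert-butyl 3-[(methoxycarbonyl)oxy]-4,4-dimethoxy-2-methylidenebutanoate (racemic) | C=C(C(=O)OC(C)(C)C)C(OC(=O)OC)C(OC)OC | intermediate
5 | 2,4-dihydroxyacetophenone | CC(=O)c1ccc(O)cc1O | starting material
6 | tert-butyl (3R)-3-(4-acetyl-3-hydroxyphenoxy)-4,4-dimethoxy-2-methylidenebutanoate | C=C(C(=O)OC(C)(C)C)[C@@H](Oc1ccc(C(C)=O)c(O)c1)C(OC)OC | intermediate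
7 | (4R)-4-(4-acetyl-3-hydroxyphenoxy)-5-hydroxy-3-methylideneoxolan-2-one (both C5 epimers) | C=C1C(=O)OC(O)[C@@H]1Oc2ccc(C(C)=O)c(O)c2 | intermediate (not isolated)
8 | (3aR,8bR)-7-acetyl-6-hydroxy-3-methylidene-3a,8b-dihydrofuro[3,2-b][1]benzofuran-2(3H)-one | C=C1[C@H]2Oc3cc(O)c(C(C)=O)cc3[C@H]2OC1=O | intermediate
9 | (3aR,8bR)-6-[(tert-butyldimethylsilyl)oxy]-7-{1-[(tert-butyldimethylsilyl)oxy]ethenyl}-3-methylidene-3a,8b-dihydrofuro[3,2-b][1]benzofuran-2(3H)-one | C=C1[C@H]2Oc3cc(O[Si](C)(C)C(C)(C)C)c(C(=C)O[Si](C)(C)C(C)(C)C)cc3[C@H]2OC1=O | intermediate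
10 | (3aR,8bR)-6-[(tert-butyldimethylsilyl)oxy]-7-{1-[(tert-butyldimethylsilyl)oxy]ethenyl}-3-methylidene-2,3,3a,8b-tetrahydrofuro[3,2-b][1]benzofuran-2-ol (lactol, present as its aluminium alkoxide) | C=C1[C@H]2Oc3cc(O[Si](C)(C)C(C)(C)C)c(C(=C)O[Si](C)(C)C(C)(C)C)cc3[C@H]2OC1O | intermediate (not isolated)
11 | (2R,3R)-6-[(tert-butyldimethylsilyl)oxy]-5-{1-[(tert-butyldimethylsilyl)oxy]ethenyl}-2-(3-hydroxyprop-1-en-2-yl)-2,3-dihydro-1-benzofuran-3-ol | C=C(CO)[C@H]1Oc2cc(O[Si](C)(C)C(C)(C)C)c(C(=C)O[Si](C)(C)C(C)(C)C)cc2[C@H]1O | intermediate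
12 | 2-[(2R,3R)-6-[(tert-butyldimethylsilyl)oxy]-5-{1-[(tert-butyldimethylsilyl)oxy]ethenyl}-3-hydroxy-2,3-dihydro-1-benzofuran-2-yl]prop-2-en-1-yl acetate | C=C(COC(C)=O)[C@H]1Oc2cc(O[Si](C)(C)C(C)(C)C)c(C(=C)O[Si](C)(C)C(C)(C)C)cc2[C@H]1O | intermediate
13 | angelic acid, (2Z)-2-methylbut-2-enoic acid | C/C=C(/C)C(=O)O | starting material
14 | (2R,3R)-2-[3-(acetyloxy)prop-1-en-2-yl]-6-[(tert-butyldimethylsilyl)oxy]-5-{1-[(tert-butyldimethylsilyl)oxy]ethenyl}-2,3-dihydro-1-benzofuran-3-yl (2Z)-2-methylbut-2-enoate | C=C(COC(C)=O)[C@H]1Oc2cc(O[Si](C)(C)C(C)(C)C)c(C(=C)O[Si](C)(C)C(C)(C)C)cc2[C@H]1OC(=O)/C(C)=C\C | intermediate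
15 | (2R,3R)-5-acetyl-2-[3-(acetyloxy)prop-1-en-2-yl]-6-hydroxy-2,3-dihydro-1-benzofuran-3-yl (2Z)-2-methylbut-2-enoate | C=C(COC(C)=O)[C@H]1Oc2cc(O)c(C(C)=O)cc2[C@H]1OC(=O)/C(C)=C\C | target

**Step count and risks**

Total steps: 9. Longest linear sequence: 9 steps (1/2 → 15).

Steps most likely to fail:

1. Step 4 (Proposed new method). Three processes could divert it. The benzylic lactone C–O bond of the product could ionise under the acid with loss of the adjacent ring proton, which aromatises the system to a benzofuran. Ring closure could occur at the ortho carbon lying between the two oxygens. The released tert-butyl cation could alkylate the arene. Fallback with known chemistry, setting out from carbonate 4 and returning at lactone 8: the etherification of step 3 is run with commercial 1-(2,4-dihydroxy-5-iodophenyl)ethanone (CC(=O)c1cc(I)c(O)cc1O) in place of 5. This should give tert-butyl (3R)-3-(4-acetyl-5-hydroxy-2-iodophenoxy)-4,4-dimethoxy-2-methylidenebutanoate F1, since ionisation of the allyl carbonate at room temperature is expected to outpace oxidative addition of the aryl iodide to zerovalent palladium. Amberlyst-15 in wet acetone should unmask tert-butyl (3R)-3-(4-acetyl-5-hydroxy-2-iodophenoxy)-2-methylidene-4-oxobutanoate F2, which is used at once because its α-proton is labile. An intramolecular Nozaki–Hiyama–Kishi reaction (CrCl2, NiCl2 cat., DMF, rt) then forms the same aryl–carbinol bond, from the iodine-bearing carbon only and without acid, to give tert-butyl 2-[(2R,3R)-5-acetyl-3,6-dihydroxy-2,3-dihydro-1-benzofuran-2-yl]prop-2-enoate F3; the chelated phenol is expected to be tolerated by the weakly basic arylchromium species. Brief TFA/CH2Cl2 at 0 °C cleaves the tert-butyl ester and lactonises the cis-hydroxy acid to 8. In this variant the cis relationship is not enforced during C–C bond formation: only the cis isomer can lactonise, and any trans hydroxy acid is removed by bicarbonate extraction.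

2. Step 3. Enantio- and regioselectivity could erode. The product aryl ether can re-ionise, because the phenoxide of an acylphenol is a fair leaving group, which would cause racemisation or drift to the linear achiral isomer. The hindered, inductively deactivated carbonate could also ionise sluggishly. Fallback, setting out from carbonate 4 and returning at 6: DABCO-catalysed substitution of 4 with 5 in THF (amine SN2′ addition–elimination followed by phenoxide SN2′, no metal–allyl intermediate) should give racemic tert-butyl 3-(4-acetyl-3-hydroxyphenoxy)-4,4-dimethoxy-2-methylidenebutanoate F4. Preparative chromatography on a chiral stationary phase then separates (R)-6 from tert-butyl (3S)-3-(4-acetyl-3-hydroxyphenoxy)-4,4-dimethoxy-2-methylidenebutanoate F5, which is discarded.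

3. Step 8. Acylation of the hindered cis-disposed secondary benzylic alcohol could be incomplete, the angelate could isomerise from Z to E, or the benzylic alcohol could eliminate on heating. Fallback, setting out from 12 and returning at 14: Steglich esterification of 12 with 2-[bis(2,2,2-trifluoroethoxy)phosphoryl]propanoic acid (DCC, DMAP cat., CH2Cl2, 0 °C) should give (2R,3R)-2-[3-(acetyloxy)prop-1-en-2-yl]-6-[(tert-butyldimethylsilyl)oxy]-5-{1-[(tert-butyldimethylsilyl)oxy]ethenyl}-2,3-dihydro-1-benzofuran-3-yl 2-[bis(2,2,2-trifluoroethoxy)phosphoryl]propanoate F6. A Still–Gennari olefination with acetaldehyde (KN(SiMe3)2, 18-crown-6, THF, −78 °C) then builds the Z-trisubstituted alkene on the ester already in place, giving 14.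

**Further compounds**

F1 | step 4 | tert-butyl (3R)-3-(4-acetyl-5-hydroxy-2-iodophenoxy)-4,4-dimethoxy-2-methylidenebutanoate | C=C(C(=O)OC(C)(C)C)[C@@H](Oc1cc(O)c(C(C)=O)cc1I)C(OC)OC
F2 | step 4 | tert-butyl (3R)-3-(4-acetyl-5-hydroxy-2-iodophenoxy)-2-methylidene-4-oxobutanoate | C=C(C(=O)OC(C)(C)C)[C@@H](Oc1cc(O)c(C(C)=O)cc1I)C=O
F3 | step 4 | tert-butyl 2-[(2R,3R)-5-acetyl-3,6-dihydroxy-2,3-dihydro-1-benzofuran-2-yl]prop-2-enoate | C=C(C(=O)OC(C)(C)C)[C@H]1Oc2cc(O)c(C(C)=O)cc2[C@H]1O
F4 | step 3 | tert-butyl 3-(4-acetyl-3-hydroxyphenoxy)-4,4-dimethoxy-2-methylidenebutanoate (racemic) | C=C(C(=O)OC(C)(C)C)C(Oc1ccc(C(C)=O)c(O)c1)C(OC)OC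
F5 | step 3 | tert-butyl (3S)-3-(4-acetyl-3-hydroxyphenoxy)-4,4-dimethoxy-2-methylidenebutanoate | C=C(C(=O)OC(C)(C)C)[C@H](Oc1ccc(C(C)=O)c(O)c1)C(OC)OC
F6 | step 8 | (2R,3R)-2-[3-(acetyloxy)prop-1-en-2-yl]-6-[(tert-butyldimethylsilyl)oxy]-5-{1-[(tert-butyldimethylsilyl)oxy]ethenyl}-2,3-dihydro-1-benzofuran-3-yl 2-[bis(2,2,2-trifluoroethoxy)phosphoryl]propanoate | C=C(COC(C)=O)[C@H]1Oc2cc(O[Si](C)(C)C(C)(C)C)c(C(=C)O[Si](C)(C)C(C)(C)C)cc2[C@H]1OC(=O)C(C)P(=O)(OCC(F)(F)F)OCC(F)(F)F
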